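Remark: both rings are numbered as in orsellinic acid (C1 carries the carboxyl carbon, C6 the methyl group). Ring A is the acyl ring with the methoxy group, ring B the ring with the free carboxyl group.

## Structural features

The target is a depside: two benzene rings of the orsellinate type joined by a single aryl ester, with the carbonyl carbon on ring A C1 and the ester oxygen on ring B C5, meta to the ring B carboxyl group. Ring A is pentasubstituted (C1 acyl, C2 OH, C3 CHO, C4 OCH3, C6 CH3; only C5 bears hydrogen). Ring B is fully substituted (C1 CO2H, C2 OH, C3 CHO, C4 OH, C5 O-acyl, C6 CH3). There is no stereocentre, so every problem is one of regiochemistry and chemoselectivity. Three groups are fragile. The aryl ester is a catechol monoester, because the free C4 hydroxyl of ring B neighbours the acylated C5 oxygen, and base can cleave it or shift the acyl group. The β-resorcylic acid unit of ring B can lose CO2 in hot acid. The two salicylaldehyde-type formyl groups are open to oxidation, hydrogenolysis and condensation. The real difficulty is to place five differentiated oxygens on two crowded rings and to join a di-ortho-substituted acid to a di-ortho-substituted phenol. The key step exploits the position of the two formyl carbons: ring A C3 lies between the C2 hydroxyl and the C4 methoxy group, and ring B C3 lies between the C2 and C4 hydroxyls and is the only unsubstituted carbon of that ring. Both are ortho to a free phenol that can hold titanium.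

## Logic of the disconnections

15 to 13: the two aryl–CHO bonds (ring A C3–CHO and ring B C3–CHO) are cut together. Both aldehydes are the most sensitive groups of 15, and removing them leaves a depside that contains only phenols, ethers, an ester and an acid. The gain is that no aldehyde has to pass through esterification or deprotection. The demand is a twofold formylation of 13 that finds C3 on each ring, stops at one formyl group per ring and leaves the ester and the carboxyl group alone; the flask intermediate is 14.

13 to 12: no skeletal bond is cut; the four O–CH2Ph bonds are re-formed (three ethers and one ester). One kind of protecting group for every acidic site of the coupling partners means a single neutral deprotection. The demand is that hydrogenolysis spares the aryl ester and that 13 is never exposed to base.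

12 to 10 and 7: the acyl C–O bond of the depside is cut. This splits the molecule into two rings of similar size, each derived from a commercial orsellinate. The demand is acylation of a phenol flanked by CH3 and OCH2Ph with an acid flanked by CH3 and OCH2Ph, which calls for a strongly activated acyl species (11) and for all other oxygens to be blocked.

7 to 4: the ring B C5–O bond is cut back to a C5–I bond. A carbon–halogen bond can be turned into a phenol through a carbon–magnesium and a carbon–boron bond (5, then 6). The demand is that metal exchange is faster than attack on the hindered benzyl ester.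

4 to 3: the C5–I bond is cut. The gain is a return to a simple tri-O-benzylated orsellinate. The demand is positional selectivity of aromatic substitution for C5 (next to CH3) over C3 (between two benzyloxy groups).

3 to 1 and 2: the three O–benzyl bonds are cut. The gain is a one-operation protection of a commercial acid. The demand is complete alkylation, including the chelated C2 hydroxyl.

10 to 9: the carboxyl O–H is traced back to the methyl ester. The demand is hydrolysis of a di-ortho-substituted benzoate without loss of CO2.

9 to 8 and 2: the O–benzyl bond on ring A C2 is cut. The gain is that the acid component has no free phenol during activation. The demand is alkylation of a chelated phenol.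

## Other disconnections considered

Alternative 1: The cut runs through ring B itself, at the C5–C6 and C1–C2 bonds, and leads to the trioxygenated diene A1 and the alkynoate A2.
- Forward key step: a polarity-matched Diels–Alder reaction would join the benzyloxy-bearing terminus of A1 to the methyl-bearing carbon of A2 and the ketene acetal carbon to the ester-bearing carbon. Loss of methanol and of the silyl groups would aromatise the adduct to A3.
- In its favour: the oxygen pattern of ring B, C5 oxygen included, is fixed by the building blocks and not by the positional preference of an aromatic substitution. On this point the alternative is the better plan, because the chosen route depends on C5-over-C3 selectivity in step 2.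
- Against it here: the differentiation is the wrong way round. A3 has the C5 oxygen benzylated and the C2 and C4 phenols free, whereas the depside coupling needs the reverse, so a protecting-group exchange would follow. A1 is a moisture-sensitive polyoxygenated diene that needs its own preparation. A2, an internal alkyne with a β-methyl group, should be a slow dienophile. The tert-butyl ester would finally be cleaved by acid beside electron-rich rings that can trap the tert-butyl cation.
- Comparison: mechanistically the cycloaddition is the equal of the substitution chemistry of steps 2 and 3 in reliability of regiochemistry. Structurally it contributes nothing to ring A, to the ester or to the aldehydes, so it replaces steps 1 to 3 only and the late formylation of 13 would still be needed. In step count it should need about twice as many operations to reach a partner equivalent to 7.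

Alternative 2: Ring A is taken apart at four carbon–carbon bonds (C1–C2, C2–C3, C4–C5, C5–C6), back to the diazoketone A4, which already contains the ester bond to ring B, and methoxyacetylene A5.
- Forward key step: Wolff rearrangement of A4 would give a vinylketene. [2+2] cycloaddition with A5, four-electron opening of the cyclobutenone, six-electron electrocyclisation and tautomerisation would then give A6.
- In its favour: the ester bond is made on an unhindered unsaturated acid, so the coupling of two di-ortho-substituted partners is avoided. On this point the alternative is the better plan. A6 also carries the ring A phenol free, one protecting group fewer, and hydrogenolysis of A6 would lead to 13, so the same endgame applies.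
- Against it here: A4 combines a diazo group with an electron-poor alkene, so dipolar self-addition is a threat, and its preparation needs a diazomethane-type acylation. A5 is volatile and polymerises easily. The sequence also builds from acyclic material a ring that can be bought as 8.
- Comparison: on regiochemistry of ring A the two plans are equal (polarity of ketene and ynol ether there, a purchased arene here). Mechanistically four consecutive pericyclic events under photolysis stand against one acylation. In step count the alternative still needs 7 and adds the preparation of A4, so it should be one to two steps longer and more hazardous.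

Alternative 3: The cut is the ring A bond between the ester-bearing and the methyl-bearing carbon (C1–C6), leading to the aryl triketo ester A7.
- Forward key step: base-mediated aldol attack of the C2 methylene on the C7 ketone, dehydration and enolisation would give the orsellinate depside A8.
- In its favour: the route is biomimetic, and the ester bond of A7 could be made by capture of an acylketene by 7, which is less sensitive to crowding than the acylation of step 6. On this point the alternative is the better plan.
- Against it here: the ring B aryloxide is a good leaving group. Claisen-type attack of C6 on the ester carbonyl and lactonisation through the C5 enol oxygen would both expel ring B, and both are favoured by an aryl ester. A8 also lacks the ring A methyl ether, so a regioselective O-methylation under basic conditions in the presence of the depside ester would have to follow.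
- Comparison: structurally A8 is a less complete ring A than the one bought as 8. Mechanistically the choice among aldol, Claisen and lactone pathways is biased the wrong way by the substrate, whereas the chosen acylation has one course only. In step count 7 is still required, and chain assembly, cyclisation and methylation should add two to three steps.

Key step: step 8

## Steps

Step 1
Reactants: 1 orsellinic acid (2,4-dihydroxy-6-methylbenzoic acid); 2 benzyl bromide
Product: 3 benzyl 2,4-bis(benzyloxy)-6-methylbenzoate
Conditions: BnBr (3.3 equiv), K2CO3, DMF, rt then 60 °C
Reagents that add atoms: benzyl bromide 2, BrCc1ccccc1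
Why: Williamson alkylation; the carboxylate reacts first at room temperature (which forestalls decarboxylation), then the C4 phenoxide, and the chelated C2 hydroxyl on warming, so one reagent masks all three acidic sites with groups that fall in one later hydrogenolysis.

Step 2
Reactants: 3 benzyl 2,4-bis(benzyloxy)-6-methylbenzoate
Product: 4 benzyl 2,4-bis(benzyloxy)-5-iodo-6-methylbenzoate
Conditions: NIS (1.05 equiv), TFA (cat.), MeCN, 0 °C → rt, dark
Reagents that add atoms: N-iodosuccinimide, O=C1CCC(=O)N1I
Why: Electrophilic aromatic iodination; both free carbons are activated by two ether oxygens, but C5 (para to the C2 ether, ortho to the C4 ether, next to CH3) is less encumbered than C3 between two benzyloxy groups, in line with the usual entry of electrophiles next to the methyl group of orcinol diethers.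

Step 3
Reactants: 4 benzyl 2,4-bis(benzyloxy)-5-iodo-6-methylbenzoate
Product: 7 benzyl 2,4-bis(benzyloxy)-5-hydroxy-6-methylbenzoate, via arylmagnesium chloride 5 (not isolated), via dimethyl arylboronate 6 (not isolated)
Conditions: i-PrMgCl·LiCl, THF, −20 → 0 °C; B(OMe)3, −20 °C → rt; then AcOH, 30% aq H2O2, 0 °C → rt
Reagents that add atoms: hydrogen peroxide, OO (the phenolic oxygen of 7); i-PrMgCl·LiCl and trimethyl borate, COB(OC)OC, leave atoms only in 5 and 6
Why: Iodine–magnesium exchange followed by borylation and oxidative 1,2-shift of the aryl group from boron to oxygen; exchange at an aryl iodide should be faster than addition to the di-ortho-substituted benzyl ester, and the oxygen enters exactly where the iodine stood.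

Step 4
Reactants: 8 methyl 2-hydroxy-4-methoxy-6-methylbenzoate; 2 benzyl bromide
Product: 9 methyl 2-(benzyloxy)-4-methoxy-6-methylbenzoate
Conditions: BnBr, K2CO3, DMF, 60 °C
Reagents that add atoms: benzyl bromide 2, BrCc1ccccc1
Why: Williamson ether synthesis on the chelated phenol, which is deprotonated by carbonate in DMF and alkylated on warming; the ether prevents self-acylation of the activated acid in step 6.

Step 5
Reactants: 9 methyl 2-(benzyloxy)-4-methoxy-6-methylbenzoate
Product: 10 2-(benzyloxy)-4-methoxy-6-methylbenzoic acid
Conditions: KOH, DMSO–H2O (4:1), 90 °C; then 1 M HCl, 0 °C
Reagents that add atoms: potassium hydroxide, [K+].[OH-] (one carboxyl oxygen)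
Why: Saponification of a di-ortho-substituted benzoate by poorly solvated hydroxide in aqueous DMSO; both ethers are inert to base, and cold acidification avoids loss of CO2 from the electron-rich acid.

Step 6
Reactants: 10 2-(benzyloxy)-4-methoxy-6-methylbenzoic acid; 7 benzyl 2,4-bis(benzyloxy)-5-hydroxy-6-methylbenzoate
Product: 12 benzyl 2,4-bis(benzyloxy)-5-{[2-(benzyloxy)-4-methoxy-6-methylbenzoyl]oxy}-6-methylbenzoate, via acyl chloride 11 (not isolated)
Conditions: (COCl)2, DMF (cat.), CH2Cl2, 0 °C → rt, concentrate; then 7, Et3N, DMAP, CH2Cl2, 0 °C → rt
Reagents that add atoms: none
Why: Acyl chloride formation followed by DMAP-catalysed O-acylation of a phenol; the ortho and para ether oxygens let the hindered acyl chloride ionise easily to an acylpyridinium or acylium species, and the C5 hydroxyl of 7 is the only free nucleophile in either partner.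

Step 7
Reactants: 12 benzyl 2,4-bis(benzyloxy)-5-{[2-(benzyloxy)-4-methoxy-6-methylbenzoyl]oxy}-6-methylbenzoate
Product: 13 2,4-dihydroxy-5-[(2-hydroxy-4-methoxy-6-methylbenzoyl)oxy]-6-methylbenzoic acid
Conditions: H2 (1 atm), 10% Pd/C, EtOAc–THF, rt
Reagents that add atoms: none
Why: Heterogeneous hydrogenolysis cleaves the three benzyl ethers and the benzyl ester while the aryl ester, the methyl ether and both arenes are inert; the neutral medium avoids acyl migration to the neighbouring C4 hydroxyl and decarboxylation.

Step 8
Reactants: 13 2,4-dihydroxy-5-[(2-hydroxy-4-methoxy-6-methylbenzoyl)oxy]-6-methylbenzoic acid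
Product: 15 target, via bis[chloro(methoxy)methyl] adduct 14 (not isolated)
Conditions: TiCl4 (7 equiv), CH2Cl2, −20 → 0 °C; Cl2CHOCH3 (3 equiv), 0 °C → rt; then ice-cold 1 M HCl–THF, rt
Reagents that add atoms: dichloromethyl methyl ether, COC(Cl)Cl (both formyl carbons); water, O (both formyl oxygens, on hydrolysis of 14)
Why: This is the Rieche formylation of phenols in its titanium-mediated, ortho-selective form. TiCl4 first turns the three phenols and the carboxyl group of 13 into titanium aryloxide and salicylate chelates with loss of HCl, then ionises Cl2CHOCH3 to the chloro(methoxy)carbenium ion, which is delivered within the complex to the ring carbon ortho to a titanium-bound oxygen; rearomatisation gives 14, whose two CHCl(OCH3) carbons are transient stereocentres of no consequence, and aqueous acid hydrolyses both to the aldehydes. No ring is closed and no stereocentre remains in 15. Ring B offers a single free carbon, C3, flanked by the C2 and C4 oxygens, so its regiochemistry is fixed by the substrate. In ring A the only free carbon ortho to the titanium-bound C2 oxygen is C3, between OH and OCH3, and chelation-controlled delivery there is expected to outrun attack at C5, which is para to that oxygen and squeezed between OCH3 and CH3. Each new formyl group is held in a chelate by its neighbouring oxygen and deactivates its ring, so one formyl group per ring is expected. The carboxyl group is tied up as a six-membered titanium salicylate, and if Cl2CHOCH3 converts part of it into the acyl chloride, the aqueous acid work-up should return the acid. The depside ester has no free ortho or para carbon on ring B for a Fries shift and should persist between 0 °C and room temperature.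

## Compound list

1 | orsellinic acid (2,4-dihydroxy-6-methylbenzoic acid) | Cc1cc(O)cc(O)c1C(=O)O | starting material
2 | benzyl bromide | BrCc1ccccc1 | starting material
3 | benzyl 2,4-bis(benzyloxy)-6-methylbenzoate | Cc1cc(OCc2ccccc2)cc(OCc2ccccc2)c1C(=O)OCc1ccccc1 | intermediate
4 | benzyl 2,4-bis(benzyloxy)-5-iodo-6-methylbenzoate | Cc1c(I)c(OCc2ccccc2)cc(OCc2ccccc2)c1C(=O)OCc1ccccc1 | intermediate
5 | benzyl 2,4-bis(benzyloxy)-5-(chloromagnesio)-6-methylbenzoate | Cc1c([Mg]Cl)c(OCc2ccccc2)cc(OCc2ccccc2)c1C(=O)OCc1ccccc1 | intermediate (not isolated)
6 | benzyl 2,4-bis(benzyloxy)-5-(dimethoxyboranyl)-6-methylbenzoate | Cc1c(B(OC)OC)c(OCc2ccccc2)cc(OCc2ccccc2)c1C(=O)OCc1ccccc1 | intermediate (not isolated)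
7 | benzyl 2,4-bis(benzyloxy)-5-hydroxy-6-methylbenzoate | Cc1c(O)c(OCc2ccccc2)cc(OCc2ccccc2)c1C(=O)OCc1ccccc1 | intermediate
8 | methyl 2-hydroxy-4-methoxy-6-methylbenzoate | COC(=O)c1c(C)cc(OC)cc1O | starting material
9 | methyl 2-(benzyloxy)-4-methoxy-6-methylbenzoate | COC(=O)c1c(C)cc(OC)cc1OCc1ccccc1 | intermediate
10 | 2-(benzyloxy)-4-methoxy-6-methylbenzoic acid | COc1cc(C)c(C(=O)O)c(OCc2ccccc2)c1 | intermediate
11 | 2-(benzyloxy)-4-methoxy-6-methylbenzoyl chloride | COc1cc(C)c(C(=O)Cl)c(OCc2ccccc2)c1 | intermediate (not isolated)
12 | benzyl 2,4-bis(benzyloxy)-5-{[2-(benzyloxy)-4-methoxy-6-methylbenzoyl]oxy}-6-methylbenzoate | COc1cc(C)c(C(=O)Oc2c(C)c(C(=O)OCc3ccccc3)c(OCc3ccccc3)cc2OCc2ccccc2)c(OCc2ccccc2)c1 | intermediate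
13 | 2,4-dihydroxy-5-[(2-hydroxy-4-methoxy-6-methylbenzoyl)oxy]-6-methylbenzoic acid | COc1cc(C)c(C(=O)Oc2c(C)c(C(=O)O)c(O)cc2O)c(O)c1 | intermediate
14 | 3-[chloro(methoxy)methyl]-5-({3-[chloro(methoxy)methyl]-2-hydroxy-4-methoxy-6-methylbenzoyl}oxy)-2,4-dihydroxy-6-methylbenzoic acid (titanium-bound in the flask, mixture of diastereomers) | COc1cc(C)c(C(=O)Oc2c(C)c(C(=O)O)c(O)c(C(Cl)OC)c2O)c(O)c1C(Cl)OC | intermediate (not isolated)
15 | 3-formyl-5-[(3-formyl-2-hydroxy-4-methoxy-6-methylbenzoyl)oxy]-2,4-dihydroxy-6-methylbenzoic acid | COc1cc(C)c(C(=O)Oc2c(C)c(C(=O)O)c(O)c(C=O)c2O)c(O)c1C=O | target

## Step count and least certain steps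

Total step count: 8 (steps 3 and 6 are one-pot operations). Longest linear sequence: 6 steps (steps 1, 2, 3, 6, 7, 8, from 1 to 15). The ring A branch (steps 4 and 5) joins at step 6.

Step 8 (key step). Several processes could spoil it:
- activation of the free carboxyl group by the dichloromethyl ether, followed by intermolecular ester formation;
- stalling after the first formylation because the polytitanated substrate separates from CH2Cl2;
- competing attack at ring A C5;
- acid-induced loss of CO2 from ring B.

The fallback keeps the carboxyl group masked during the C–C bond formation and removes the mask afterwards. It sets out from 13 and comes back at 15. Selective alkylation of the carboxylate of 13 (BnBr, KHCO3, DMF, rt) should give benzyl 2,4-dihydroxy-5-[(2-hydroxy-4-methoxy-6-methylbenzoyl)oxy]-6-methylbenzoate F1. The same twofold Rieche formylation on this ester should give benzyl 3-formyl-5-[(3-formyl-2-hydroxy-4-methoxy-6-methylbenzoyl)oxy]-2,4-dihydroxy-6-methylbenzoate F2. Brief hydrogenolysis (H2, 10% Pd/C, EtOAc, stopped after one equivalent of hydrogen) should release 15, because the chelated aldehydes are reduced more slowly than a benzyl ester is cleaved.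

Step 2. Competing iodination at C3 or twofold iodination may occur, because both free carbons are activated by two ether oxygens and the preference for C5 rests on sterics alone. The fallback places the C5 oxygen by a mechanistically para-selective oxidation before any protection. It sets out from 1 and comes back at 7, bypassing steps 1 to 3. Elbs persulfate oxidation of 1 (K2S2O8, aq KOH, 10 °C) attacks para to the C2 phenoxide and should give the aryl sulfate, 2,4-dihydroxy-6-methyl-5-(sulfooxy)benzoic acid dipotassium salt F3. Exhaustive benzylation of the carboxylate and both phenols (BnBr, K2CO3, DMF) leaves the unreactive sulfate monoester in place and should give the potassium salt of benzyl 2,4-bis(benzyloxy)-6-methyl-5-(sulfooxy)benzoate F4. Hydrolysis of the sulfate (aq HCl, THF, 60 °C) should then free the C5 hydroxyl and give 7.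

Step 3. The likely failures are:
- slow iodine–magnesium exchange at the electron-rich, doubly flanked iodide, with protonation of the aryl–magnesium species on work-up;
- addition of the Grignard reagent to the ester;
- incomplete borylation;
- over-oxidation of the electron-rich phenol by excess peroxide.

The fallback installs the oxygen without an organometallic. It sets out from 3 and comes back at 7. Vilsmeier–Haack formylation of 3 (POCl3, DMF, 70 °C) should give benzyl 2,4-bis(benzyloxy)-5-formyl-6-methylbenzoate F5. Baeyer–Villiger oxidation with migration of the electron-rich aryl group (mCPBA, CH2Cl2, rt) should give benzyl 2,4-bis(benzyloxy)-5-(formyloxy)-6-methylbenzoate F6. Mild methanolysis of the formate (Et3N, MeOH, rt) should give 7.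

Step 6. Acylation may be slow because both the acyl carbon and the phenol oxygen carry two ortho substituents, so that unreacted acyl chloride is hydrolysed on work-up. The fallback replaces base-mediated addition–elimination at the crowded acyl chloride by acid-mediated transfer of a linear acylium ion. It sets out from 10 and 7 and comes back at 12. Treatment of 10 with trifluoroacetic anhydride in toluene at room temperature should form 2-(benzyloxy)-4-methoxy-6-methylbenzoic trifluoroacetic anhydride F7 in the flask. Ionisation of F7, assisted by the ortho and para ether oxygens, and capture of the acylium ion by the C5 hydroxyl of 7 should give 12.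

## Further compounds

F1 | step 8 | benzyl 2,4-dihydroxy-5-[(2-hydroxy-4-methoxy-6-methylbenzoyl)oxy]-6-methylbenzoate | COc1cc(C)c(C(=O)Oc2c(C)c(C(=O)OCc3ccccc3)c(O)cc2O)c(O)c1
F2 | step 8 | benzyl 3-formyl-5-[(3-formyl-2-hydroxy-4-methoxy-6-methylbenzoyl)oxy]-2,4-dihydroxy-6-methylbenzoate | COc1cc(C)c(C(=O)Oc2c(C)c(C(=O)OCc3ccccc3)c(O)c(C=O)c2O)c(O)c1C=O
F3 | step 2 | 2,4-dihydroxy-6-methyl-5-(sulfooxy)benzoic acid dipotassium salt | Cc1c(OS(=O)(=O)[O-])c(O)cc(O)c1C(=O)[O-].[K+].[K+]
F4 | step 2 | benzyl 2,4-bis(benzyloxy)-6-methyl-5-(sulfooxy)benzoate potassium salt | Cc1c(OS(=O)(=O)[O-])c(OCc2ccccc2)cc(OCc2ccccc2)c1C(=O)OCc1ccccc1.[K+]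
F5 | step 3 | benzyl 2,4-bis(benzyloxy)-5-formyl-6-methylbenzoate | Cc1c(C=O)c(OCc2ccccc2)cc(OCc2ccccc2)c1C(=O)OCc1ccccc1
F6 | step 3 | benzyl 2,4-bis(benzyloxy)-5-(formyloxy)-6-methylbenzoate | Cc1c(OC=O)c(OCc2ccccc2)cc(OCc2ccccc2)c1C(=O)OCc1ccccc1
F7 | step 6 | 2-(benzyloxy)-4-methoxy-6-methylbenzoic trifluoroacetic anhydride | COc1cc(C)c(C(=O)OC(=O)C(F)(F)F)c(OCc2ccccc2)c1
A1 | alternative 1 | 4-(benzyloxy)-1-methoxy-1,3-bis(trimethylsilyloxy)buta-1,3-diene (alkene geometry not defining for the aromatic product) | COC(O[Si](C)(C)C)=CC(O[Si](C)(C)C)=COCc1ccccc1
A2 | alternative 1 | tert-butyl but-2-ynoate | CC#CC(=O)OC(C)(C)C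
A3 | alternative 1 | tert-butyl 5-(benzyloxy)-2,4-dihydroxy-6-methylbenzoate | Cc1c(OCc2ccccc2)c(O)cc(O)c1C(=O)OC(C)(C)C
A4 | alternative 2 | 4,6-bis(benzyloxy)-3-[(benzyloxy)carbonyl]-2-methylphenyl (2E)-5-diazo-3-methyl-4-oxopent-2-enoate | O=C(/C=C(\C)C(=O)C=[N+]=[N-])Oc1c(C)c(C(=O)OCc2ccccc2)c(OCc2ccccc2)cc1OCc1ccccc1
A5 | alternative 2 | methoxyacetylene (methoxyethyne) | COC#C
A6 | alternative 2 | benzyl 2,4-bis(benzyloxy)-5-[(2-hydroxy-4-methoxy-6-methylbenzoyl)oxy]-6-methylbenzoate | COc1cc(C)c(C(=O)Oc2c(C)c(C(=O)OCc3ccccc3)c(OCc3ccccc3)cc2OCc2ccccc2)c(O)c1
A7 | alternative 3 | 4,6-bis(benzyloxy)-3-[(benzyloxy)carbonyl]-2-methylphenyl 3,5,7-trioxooctanoate | CC(=O)CC(=O)CC(=O)CC(=O)Oc1c(C)c(C(=O)OCc2ccccc2)c(OCc2ccccc2)cc1OCc1ccccc1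
A8 | alternative 3 | benzyl 2,4-bis(benzyloxy)-5-[(2,4-dihydroxy-6-methylbenzoyl)oxy]-6-methylbenzoate | Cc1cc(O)cc(O)c1C(=O)Oc1c(C)c(C(=O)OCc2ccccc2)c(OCc2ccccc2)cc1OCc1ccccc1
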